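## The problem

Cupressuflavone is two apigenin units joined through C8 and C8'' of their rings A. That bond lies between two phloroglucinol-type rings whose four ortho carbons (C7, C8a, C7'', C8a'') all carry oxygen, so it is a tetra-ortho-substituted biaryl bond that is hard to forge between finished halves. There are no stereocentres. The only stereo-element is the axis, which carries no descriptor in the target structure, so nothing has to be relayed and racemic material is the goal. The real selectivity problem is positional. On each ring A the two oxygens ortho to the axis are chemically almost alike, yet one must become the pyranone oxygen O1 and the other the free 7-hydroxyl, and the carbonyl carbon C4 must enter at C4a and not at C6. A slip at either point gives 6-linked isomers. The free hexaphenol and its phloroglucinol biaryl precursors oxidise in air. A 5-hydroxy-4-chromenone opens and recloses onto the C5 oxygen in hot aqueous acid (Wessely–Moser rearrangement), which would move the linkage from C8 to C6. The phenols are therefore carried as ethers and freed last under anhydrous conditions. The enabling feature is that ring A is a 1,3,5-trioxygenated benzene with C8 sitting between C7–O and C8a–O. This is the pattern that results when an aryl ynol ether (C8 and C7 with the C7 oxygen) joins a 3-alkoxy vinylketene (C8a with its oxygen, C4a, C5 with its oxygen, C6). If the aryl group on the alkyne is the other ring A, the axis exists before the second ring does. The ketene oxygen is then the only free hydroxyl, at the carbon that must carry O1.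

## Retrosynthesis

**23 to 22.** The six O–alkyl bonds are cut last. Target 23 is traced to the hexa-ether 22, in which one half carries ethyl and the other methyl ethers on ring A and both rings B are anisyl. The ethyl groups are the alkoxy groups that the annulation partners 7 and 11 bring in, and they leave in the same operation as the methyl groups. Keeping every phenol masked until here avoids air oxidation and the acid-induced shift of the biaryl bond. The forward step must cleave six ethers without opening a pyranone.

**22 to 19 and 20.** Both pyranone rings are opened at O1–C2, giving the bis(1,3-diketone) 21. The C3–C2 bonds are then cut to the diacetyl biaryl 19 and two molecules of 4-methoxybenzoyl chloride 20. The neighbouring option, joining two finished flavones at C8, would make the most hindered bond of the molecule last and offers no control between C6 and C8. Building both rings C at once on a preformed biaryl needs only classical carbonyl chemistry. The forward reactions must acylate two hindered methyl ketone enolates and close onto the only free hydroxyl of each ring.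

**19 to 17.** The two aryl–acetyl bonds (C4a–C4 in each half) are cut to the biaryl diol 17. Each ring has two free CH positions, one ortho to the free hydroxyl (wanted) and one between two alkoxy groups. The free hydroxyls decide between them: O-acetylation to diacetate 18 and Fries rearrangement hold the acyl group ortho as a chelate. This is where the distinction between O1 and O7 is used.

**17 to 16.** One O–benzyl bond is cut. The benzyl group marks O1 of the first ring A through coupling and annulation, where a free ortho phenol would add to the ynol ether. Hydrogenolysis removes it without touching the methyl and ethyl ethers.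

**16 to 7 and 11 (key).** Three bonds of the second ring A are cut: C8–C8a, C6–C7 and C4a–C8a. This leads to the aryl ynol ether 7 and 3-ethoxycyclobutenone 11, which serves as the latent vinylketene 12. The neighbouring cuts are a direct C8–C8'' coupling of two 2,6-dioxygenated aryl partners or an oxidative phenol coupling. Both must create a bond with four ortho substituents, and the oxidative version also gives ortho/para mixtures. The annulation makes no bond at a hindered centre, because the future axis is the unhindered aryl–alkyne bond of 7. It also delivers the new ring with one free hydroxyl exactly at C8a. A whole arene is removed in one step. The forward reaction must orient the ketene–alkyne union correctly and run below the temperature at which 7 fragments.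

**7 to 1 and 4.** The Csp2–Csp bond is cut to aryl iodide 3 and ethoxyacetylene 4, joined by Negishi coupling through acetylide 5 and zinc reagent 6. Iodide 3 comes from 3,5-dimethoxyphenol 1 by ortho-iodination to 2 and benzylation. A small linear alkynylzinc is the partner best suited to a doubly ortho-substituted iodide.

**11 to 4 and 8.** The four-membered ring is cut across C1–C2 and C3–C4 to ethoxyacetylene 4 and dichloroketene 9, generated from trichloroacetyl chloride 8. Adduct 10 is dechlorinated reductively to 11. Where 11 can be bought, these two steps fall away.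

## Roads not taken

**Alternative 1:** The cut removes both rings A at C7–C8 and C4a–C5. It leaves two 2-anisyl-4-pyranones joined at C6 by a CH2–CH2 bridge, 6,6'-(ethane-1,2-diyl)bis[2-(4-methoxyphenyl)-4H-pyran-4-one] A1, whose bridge carbons are the future C8 and C8''. In the forward key step A1 would be heated with two equivalents of a doubly activated malonic ester. Each bridge methylene would be acylated (C7–C8) and the second malonyl carbonyl would condense at the adjacent pyranone carbon (C4a–C5). The product would be cupressuflavone 4',4'''-dimethyl ether A2, two ether cleavages short of 23.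
- Merits: it is the most convergent plan. The crowded axis starts as an sp3–sp3 bond, O1 is already in the pyranone so the O1/O7 question never arises, and ring A appears with free hydroxyls.
- Weak points: thermal malonyl transfer is reliable with enol- or enamine-type 1,3-dinucleophiles that close a ring through a heteroatom. Here both nucleophilic sites are carbon: a weakly acidic vinylogous methylene and the electron-poor C3 of a 4-pyranone. Two such annulations must also occur on adjacent carbons. O-Acylation and pyranone ring-opening are likely diversions, and base cannot be used freely.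
- Comparison: this road is shorter on paper and better on protecting groups. The chosen plan sets against it a key step whose reaction class is established under neutral conditions and intermediates that are stable ethers.

**Alternative 2:** The cut is C8–C8'' itself, between two molecules of phenol 1 tied through their oxygens as di-tert-butylbis(3,5-dimethoxyphenoxy)silane A3. In the forward key step, anodic oxidation in a fluorinated alcohol would join two unfunctionalised ortho carbons. It would close the seven-membered 6,6-di-tert-butyl-1,3,9,11-tetramethoxydibenzo[d,f][1,3,2]dioxasilepine A4. Desilylation would then free both O1 phenols.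
- Merits: about three operations reach a symmetric biaryl with both O1 oxygens marked and uniform methyl ethers. No halogen or metal is needed, and the tether enforces ortho,ortho' coupling.
- Weak points: anodic phenol couplings of this kind rely on a free hydroxyl, and silyl ethers are normally the unreactive partners. The radical cation of a 1,3,5-trioxygenated ring is most reactive at the carbon between the two methoxy groups, so the tether must overrule the electronic preference. The bridged product is likely easier to oxidise than the substrate. Aryl Si–O bonds are labile in an acidic fluoroalcohol, and a tetra-ortho-substituted bond must still be formed directly.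
- Comparison: in step count and uniformity of protecting groups this road is better. The chosen plan sets against it that no bond is made at a hindered position and that its key step does not depend on an untested electrode reaction.

**Alternative 3:** The cut is one bond from C8 (and C8'') to an ortho carbon in each ring A. It leads back to 6,6'-(ethane-1,2-diyl)bis(4-methoxy-2H-pyran-2-one) A5. In the forward key step an alkoxide base with heat would open both lactones. Each bridge methylene would attack its own ester carbonyl in a Claisen closure, and aromatisation would give 4,4'-dimethoxybiphenyl-2,2',6,6'-tetraol A6.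
- Merits: the precursor is one oxidative dimerisation away from a commercial methylpyranone, and the axis again starts as an sp3–sp3 bond. Every free ring carbon of A6 lies between a hydroxyl and the methoxy group, so acylation has no regiochemical choice and the acetyl group itself selects O1. This is cleaner than the chelation argument the chosen plan needs.
- Weak points: after lactone opening the centre of the molecule is a 1,4-diketone. Five-membered aldol closure and relactonisation compete with the double six-membered Claisen closure. A6 is a free, air-sensitive tetraphenol whose unchelated 7-hydroxyls must be carried through the aroylation as extra esters or protected.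
- Comparison: this road is shorter to the biaryl and unambiguous in the acylation. The chosen plan sets against it a precedented key reaction class and robust, chromatographable ether intermediates throughout.

Key step: step 6

Assumption: the target structure carries no descriptor for the 8,8'' axis, so the racemic biaryl is taken as the goal and no step is asked to control the sense of the axis.

## Route

Step 1
Reactants: 1 3,5-dimethoxyphenol
Product: 2 2-iodo-3,5-dimethoxyphenol
Conditions: I2, NaHCO3, THF/H2O, 0 °C
Reagents that add atoms: iodine, II
Why: Electrophilic aromatic iodination of the phenol under weakly basic conditions; attack ortho to the hydroxyl (between OH and OMe) is expected over the more shielded carbon between the two methoxy groups, and one equivalent of iodine at 0 °C limits di-iodination.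

Step 2
Reactants: 2 2-iodo-3,5-dimethoxyphenol
Product: 3 1-(benzyloxy)-2-iodo-3,5-dimethoxybenzene
Conditions: BnBr, K2CO3, DMF, rt
Reagents that add atoms: benzyl bromide, BrCc1ccccc1
Why: Williamson ether synthesis on the phenoxide; the benzyl group marks the oxygen that will become O1 of the first half and prevents later addition of this phenol to the ynol ether.

Step 3
Reactants: 3 1-(benzyloxy)-2-iodo-3,5-dimethoxybenzene; 4 ethoxyacetylene
Product: 7 1-(benzyloxy)-2-(ethoxyethynyl)-3,5-dimethoxybenzene, via (ethoxyethynyl)lithium 5 (not isolated), via chloro(ethoxyethynyl)zinc 6 (not isolated)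
Conditions: 4, n-BuLi, THF, −78 °C; ZnCl2, −78 → 0 °C; then 3, Pd(PPh3)4 (5 mol %), rt → 45 °C; purification on Et3N-deactivated silica
Reagents that add atoms: none
Why: Negishi coupling: deprotonation of 4 gives 5, transmetalation to zinc gives 6, and zerovalent palladium from Pd(PPh3)4 inserts into the C–I bond of 3; the linear alkynylzinc is small enough to transmetalate at the doubly ortho-substituted centre, and the neutral conditions spare the acid-sensitive ynol ether.

Step 4
Reactants: 4 ethoxyacetylene; 8 trichloroacetyl chloride
Product: 10 4,4-dichloro-3-ethoxycyclobut-2-en-1-one, via dichloroketene 9 (not isolated)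
Conditions: Zn–Cu couple, Et2O/DME, rt, slow addition of 8
Reagents that add atoms: none
Why: Zinc dechlorination of 8 gives ketene 9, which undergoes [2+2] cycloaddition with the ynol ether; the unsubstituted, nucleophilic alkyne carbon bonds to the ketene carbonyl carbon, so the ethoxy group ends at C3 and the chlorines at C4.

Step 5
Reactants: 10 4,4-dichloro-3-ethoxycyclobut-2-en-1-one
Product: 11 3-ethoxycyclobut-2-en-1-one
Conditions: Zn dust, AcOH, TMEDA, EtOH, 0 °C → rt
Reagents that add atoms: none
Why: Reductive dechlorination of an α,α-dichloro ketone by zinc, as in the standard preparation of cyclobutenones from dichloroketene adducts; the amine buffer keeps the medium mild enough for the vinylogous ester.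

Step 6
Reactants: 7 1-(benzyloxy)-2-(ethoxyethynyl)-3,5-dimethoxybenzene; 11 3-ethoxycyclobut-2-en-1-one
Product: 16 2'-(benzyloxy)-4,6-diethoxy-4',6'-dimethoxybiphenyl-2-ol, via vinylketene 12 (not isolated), via aryl vinylcyclobutenone 13 (not isolated), via dienylketene 14 (not isolated), via cyclohexadienone 15 (not isolated)
Conditions: 7 (1 equiv), 11 (2 equiv), toluene, 80 °C, then 110 °C, sealed tube, argon
Reagents that add atoms: none
Why: Danheiser benzannulation: on heating, 11 opens reversibly by a four-electron electrocyclic reaction to vinylketene 12. Ynol ether 7 adds across the ketene C=C in a [2+2] cycloaddition in which its aryl-bearing carbon bonds to the ketene carbonyl carbon (C8–C8a) and its oxygen-bearing carbon to the ketene α-carbon (C7–C6), giving cyclobutenone 13. A second four-electron opening gives dienylketene 14, a six-electron electrocyclisation forms C4a–C8a and closes ring A as cyclohexadienone 15, and enolisation gives phenol 16. The closest known reaction type is the benzannulation of cyclobutenones with alkoxy- and siloxyalkynes, which gives resorcinol monoethers with the same placement of hydroxyl, alkyne substituent and alkoxy group. No stereocentre survives, since the sp3 centre of 13 is lost on ring-opening and the axis forms racemic. The selectivity needed is the orientation of the [2+2] step: direct lone-pair donation from the ethoxy oxygen makes the aryl-bearing carbon the nucleophilic terminus and should outweigh the opposing bias of the electron-rich aryl group, and bonding of that bulky carbon to the unhindered sp carbon of the ketene is also the less crowded mode. Only the ketene oxygen ends as a free hydroxyl, at the carbon that will carry O1, while the crowded axis is simply the former aryl–alkyne bond. An excess of 11 and a ceiling of 110 °C keep capture of 7 ahead of its retro-ene loss of ethylene.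

Step 7
Reactants: 16 2'-(benzyloxy)-4,6-diethoxy-4',6'-dimethoxybiphenyl-2-ol
Product: 17 4,6-diethoxy-4',6'-dimethoxybiphenyl-2,2'-diol
Conditions: H2 (1 atm), Pd/C, EtOAc/EtOH, rt
Reagents that add atoms: none
Why: Hydrogenolysis of the benzyl aryl ether; methyl and ethyl ethers and the arenes are inert, so exactly the two hydroxyls destined to become O1 and O1'' are free.

Step 8
Reactants: 17 4,6-diethoxy-4',6'-dimethoxybiphenyl-2,2'-diol
Product: 19 1,1'-(4,6-diethoxy-2,2'-dihydroxy-4',6'-dimethoxybiphenyl-3,3'-diyl)di(ethan-1-one), via biaryl diacetate 18 (not isolated)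
Conditions: Ac2O, BF3·OEt2, AcOH, 0 → 70 °C; then aq. NaOAc, MeOH, 60 °C
Reagents that add atoms: acetic anhydride, CC(=O)OC(C)=O
Why: O-Acetylation followed by Lewis-acid Fries rearrangement, as used to make 2-hydroxy-4,6-dialkoxyacetophenones from phloroglucinol diethers; coordination of boron between the phenol oxygen and the new carbonyl makes the ortho-hydroxy ketone the thermodynamic sink, so the acetyl group should settle at C3 and C3' and not at the carbon between two alkoxy groups.

Step 9
Reactants: 19 1,1'-(4,6-diethoxy-2,2'-dihydroxy-4',6'-dimethoxybiphenyl-3,3'-diyl)di(ethan-1-one); 20 4-methoxybenzoyl chloride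
Product: 21 1,1'-(4,6-diethoxy-2,2'-dihydroxy-4',6'-dimethoxybiphenyl-3,3'-diyl)bis[3-(4-methoxyphenyl)propane-1,3-dione]
Conditions: LiN(SiMe3)2 (7 equiv), THF, −78 → −10 °C; 20 (2.2 equiv), −78 °C → rt; aq. HCl
Reagents that add atoms: none
Why: Crossed Claisen C-aroylation of the lithium dianion (phenoxide plus ketone enolate) on each half, the one-flask form of the Baker–Venkataraman sequence; any O-aroylated material rearranges under the excess base to the same 1,3-diketone.

Step 10
Reactants: 21 1,1'-(4,6-diethoxy-2,2'-dihydroxy-4',6'-dimethoxybiphenyl-3,3'-diyl)bis[3-(4-methoxyphenyl)propane-1,3-dione]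
Product: 22 5,7-diethoxy-5',7'-dimethoxy-2,2'-bis(4-methoxyphenyl)-4H,4'H-[8,8'-bichromene]-4,4'-dione
Conditions: H2SO4 (cat.), AcOH, 95 °C
Reagents that add atoms: none
Why: Acid-catalysed cyclodehydration of 2-hydroxyaryl 1,3-diketones to 4H-chromen-4-ones; each ring has only one free hydroxyl, the one ortho to the axis, so closure can only give the 8,8'-linked bichromenone, and with the C5 oxygens alkylated no reclosure onto C5–O is possible.

Step 11
Reactants: 22 5,7-diethoxy-5',7'-dimethoxy-2,2'-bis(4-methoxyphenyl)-4H,4'H-[8,8'-bichromene]-4,4'-dione
Product: 23 cupressuflavone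
Conditions: BBr3 (excess), CH2Cl2, −78 °C → rt; then ice/H2O
Reagents that add atoms: none
Why: Lewis-acid cleavage of aryl alkyl ethers: BBr3 coordinates each ether oxygen and bromide removes methyl or ethyl by SN2, the chelated 5-O-alkyl groups first and the 7-O-alkyl groups last; the anhydrous, non-protic medium avoids pyranone opening and hence the Wessely–Moser shift of the biaryl bond from C8 to C6.

## Compound list

1 | 3,5-dimethoxyphenol | COc1cc(O)cc(OC)c1 | starting material
2 | 2-iodo-3,5-dimethoxyphenol | COc1cc(O)c(I)c(OC)c1 | intermediate
3 | 1-(benzyloxy)-2-iodo-3,5-dimethoxybenzene | COc1cc(OC)c(I)c(OCc2ccccc2)c1 | intermediate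
4 | ethoxyacetylene | C#COCC | starting material
5 | (ethoxyethynyl)lithium | [Li]C#COCC | intermediate (not isolated)
6 | chloro(ethoxyethynyl)zinc | Cl[Zn]C#COCC | intermediate (not isolated)
7 | 1-(benzyloxy)-2-(ethoxyethynyl)-3,5-dimethoxybenzene | CCOC#Cc1c(OC)cc(OC)cc1OCc1ccccc1 | intermediate
8 | trichloroacetyl chloride | O=C(Cl)C(Cl)(Cl)Cl | starting material
9 | dichloroketene | O=C=C(Cl)Cl | intermediate (not isolated)
10 | 4,4-dichloro-3-ethoxycyclobut-2-en-1-one | CCOC1=CC(=O)C1(Cl)Cl | intermediate
11 | 3-ethoxycyclobut-2-en-1-one | CCOC1=CC(=O)C1 | intermediate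
12 | 3-ethoxybuta-1,3-dien-1-one | C=C(OCC)C=C=O | intermediate (not isolated)
13 | 2-[2-(benzyloxy)-4,6-dimethoxyphenyl]-3-ethoxy-4-(1-ethoxyethenyl)cyclobut-2-en-1-one (racemic) | O=C1C(c2c(OC)cc(OC)cc2OCc2ccccc2)=C(OCC)C1C(OCC)=C | intermediate (not isolated)
14 | (3E)-2-[2-(benzyloxy)-4,6-dimethoxyphenyl]-3,5-diethoxyhexa-1,3,5-trien-1-one (ketene and vinyl ether arms cis) | O=C=C(c1c(OC)cc(OC)cc1OCc1ccccc1)/C(OCC)=C\C(OCC)=C | intermediate (not isolated)
15 | 2-[2-(benzyloxy)-4,6-dimethoxyphenyl]-3,5-diethoxycyclohexa-2,4-dien-1-one | O=C1CC(OCC)=CC(OCC)=C1c1c(OC)cc(OC)cc1OCc1ccccc1 | intermediate (not isolated)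
16 | 2'-(benzyloxy)-4,6-diethoxy-4',6'-dimethoxybiphenyl-2-ol | CCOc1cc(O)c(-c2c(OC)cc(OC)cc2OCc2ccccc2)c(OCC)c1 | intermediate
17 | 4,6-diethoxy-4',6'-dimethoxybiphenyl-2,2'-diol | CCOc1cc(O)c(-c2c(OC)cc(OC)cc2O)c(OCC)c1 | intermediate
18 | 4,6-diethoxy-4',6'-dimethoxybiphenyl-2,2'-diyl diacetate | CCOc1cc(OC(C)=O)c(-c2c(OC)cc(OC)cc2OC(C)=O)c(OCC)c1 | intermediate (not isolated)
19 | 1,1'-(4,6-diethoxy-2,2'-dihydroxy-4',6'-dimethoxybiphenyl-3,3'-diyl)di(ethan-1-one) | CCOc1c(C(C)=O)c(O)c(-c2c(OC)cc(OC)c(C(C)=O)c2O)c(OCC)c1 | intermediate
20 | 4-methoxybenzoyl chloride | COc1ccc(cc1)C(Cl)=O | starting material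
21 | 1,1'-(4,6-diethoxy-2,2'-dihydroxy-4',6'-dimethoxybiphenyl-3,3'-diyl)bis[3-(4-methoxyphenyl)propane-1,3-dione] | CCOc1c(C(=O)CC(=O)c2ccc(OC)cc2)c(O)c(-c2c(OC)cc(OC)c(C(=O)CC(=O)c3ccc(OC)cc3)c2O)c(OCC)c1 | intermediate
22 | 5,7-diethoxy-5',7'-dimethoxy-2,2'-bis(4-methoxyphenyl)-4H,4'H-[8,8'-bichromene]-4,4'-dione | O=c1cc(-c2ccc(OC)cc2)oc2c(-c3c(OC)cc(OC)c4c(=O)cc(-c5ccc(OC)cc5)oc34)c(OCC)cc(OCC)c12 | intermediate
23 | cupressuflavone, 5,5',7,7'-tetrahydroxy-2,2'-bis(4-hydroxyphenyl)-4H,4'H-[8,8'-bichromene]-4,4'-dione (racemic axis) | O=c1cc(-c2ccc(O)cc2)oc2c(-c3c(O)cc(O)c4c(=O)cc(-c5ccc(O)cc5)oc34)c(O)cc(O)c12 | target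

## Step count and least certain steps

Total step count: 11. Longest linear sequence: 9 steps (steps 1, 2, 3, 6, 7, 8, 9, 10, 11); steps 4 and 5 form the short second branch.

**Step 6 (key step).** Four processes could defeat it:
- thermal retro-ene fragmentation of the ethyl ynol ether to an arylketene and ethylene before it is captured;
- sluggish opening of the donor-stabilised cyclobutenone, so that the vinylketene is consumed by self-condensation;
- reversal of the [2+2] orientation, because the electron-rich aryl group opposes the polarisation set by the ethoxy group;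
- stalling at the vinylcyclobutenone stage.

The fallback abandons the annulation for a copper-mediated biaryl coupling and accepts a symmetric, all-methyl series. It sets out from 3 and returns to the route at 23. Ullmann homocoupling of iodide 3 with copper bronze in hot DMF should give 2,2'-bis(benzyloxy)-4,4',6,6'-tetramethoxybiphenyl F1. Hydrogenolysis should give 4,4',6,6'-tetramethoxybiphenyl-2,2'-diol F2. The operations of steps 8 to 10 should then give in turn 1,1'-(2,2'-dihydroxy-4,4',6,6'-tetramethoxybiphenyl-3,3'-diyl)di(ethan-1-one) F3, 1,1'-(2,2'-dihydroxy-4,4',6,6'-tetramethoxybiphenyl-3,3'-diyl)bis[3-(4-methoxyphenyl)propane-1,3-dione] F4 (with 20) and 5,5',7,7'-tetramethoxy-2,2'-bis(4-methoxyphenyl)-4H,4'H-[8,8'-bichromene]-4,4'-dione F5. BBr3 cleavage as in step 11 should then give 23.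

**Step 1.** The iodination may lose regiocontrol, with attack at the carbon between the two methoxy groups or double iodination. The fallback replaces electrophilic substitution by directed ortho-metalation. It sets out from 1 and returns at 2. Protection with chloromethyl methyl ether and i-Pr2NEt should give 1,3-dimethoxy-5-(methoxymethoxy)benzene F6. n-BuLi in THF should lithiate between the acetal oxygen and a methoxy group to give [2,4-dimethoxy-6-(methoxymethoxy)phenyl]lithium F7. Iodine should then give 2-iodo-1,5-dimethoxy-3-(methoxymethoxy)benzene F8, and HCl in methanol should release 2.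

**Step 3.** Oxidative addition at the hindered, electron-rich iodide may be slow and let the acetylide homocouple. The ynol ether may also be hydrated to an arylacetic ester during isolation. The fallback builds the triple bond by elimination instead of cross-coupling. It sets out from 3 and returns at 7. Iodine–lithium exchange with n-BuLi at −78 °C should give [2-(benzyloxy)-4,6-dimethoxyphenyl]lithium F9. Acylation with 2-ethoxy-N-methoxy-N-methylacetamide should give 1-[2-(benzyloxy)-4,6-dimethoxyphenyl]-2-ethoxyethan-1-one F10. KOt-Bu and N-phenyltriflimide should convert this to 1-[2-(benzyloxy)-4,6-dimethoxyphenyl]-2-ethoxyethenyl trifluoromethanesulfonate F11. Further KOt-Bu should eliminate triflate to give 7.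

**Step 8.** The acyl group may enter para to the hydroxyl, at the carbon between two alkoxy groups. The rearrangement may stop after one ring, or the ether next to the new ketone may be partly cleaved. The fallback delivers the three-carbon unit from the phenol oxygen, so that ring closure can only reach the ortho carbon. It sets out from 17 and returns at 22, bypassing steps 8 to 10. Conjugate addition of both phenols to ethyl 3-(4-methoxyphenyl)propiolate (K2CO3, DMF) should give diethyl 3,3'-[(4,6-diethoxy-4',6'-dimethoxybiphenyl-2,2'-diyl)bis(oxy)]bis[3-(4-methoxyphenyl)prop-2-enoate] F12. Saponification with LiOH should give 3,3'-[(4,6-diethoxy-4',6'-dimethoxybiphenyl-2,2'-diyl)bis(oxy)]bis[3-(4-methoxyphenyl)prop-2-enoic acid] F13. Intramolecular Friedel–Crafts acylation in P2O5/MeSO3H should then close both pyranones to 22.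

**Step 9.** The twofold aroylation may stop at a mono-diketone, or at O-aroyl esters that fail to rearrange at the hindered phenol. The fallback replaces acylation by condensation with an aldehyde followed by oxidation. It sets out from 19 and returns at 22, bypassing 21 and step 10. Claisen–Schmidt condensation with 4-methoxybenzaldehyde (KOH, EtOH) should give (2E,2'E)-1,1'-(4,6-diethoxy-2,2'-dihydroxy-4',6'-dimethoxybiphenyl-3,3'-diyl)bis[3-(4-methoxyphenyl)prop-2-en-1-one] F14. Catalytic I2 in DMSO at 130 °C should effect oxa-Michael closure and dehydrogenation to 22.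

## Further compounds

F1 | step 6 | 2,2'-bis(benzyloxy)-4,4',6,6'-tetramethoxybiphenyl | COc1cc(OC)c(-c2c(OC)cc(OC)cc2OCc2ccccc2)c(OCc2ccccc2)c1
F2 | step 6 | 4,4',6,6'-tetramethoxybiphenyl-2,2'-diol | COc1cc(O)c(-c2c(O)cc(OC)cc2OC)c(OC)c1
F3 | step 6 | 1,1'-(2,2'-dihydroxy-4,4',6,6'-tetramethoxybiphenyl-3,3'-diyl)di(ethan-1-one) | COc1cc(OC)c(-c2c(OC)cc(OC)c(C(C)=O)c2O)c(O)c1C(C)=O
F4 | step 6 | 1,1'-(2,2'-dihydroxy-4,4',6,6'-tetramethoxybiphenyl-3,3'-diyl)bis[3-(4-methoxyphenyl)propane-1,3-dione] | COc1cc(OC)c(-c2c(OC)cc(OC)c(C(=O)CC(=O)c3ccc(OC)cc3)c2O)c(O)c1C(=O)CC(=O)c1ccc(OC)cc1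
F5 | step 6 | 5,5',7,7'-tetramethoxy-2,2'-bis(4-methoxyphenyl)-4H,4'H-[8,8'-bichromene]-4,4'-dione | O=c1cc(-c2ccc(OC)cc2)oc2c(-c3c(OC)cc(OC)c4c(=O)cc(-c5ccc(OC)cc5)oc34)c(OC)cc(OC)c12
F6 | step 1 | 1,3-dimethoxy-5-(methoxymethoxy)benzene | COCOc1cc(OC)cc(OC)c1
F7 | step 1 | [2,4-dimethoxy-6-(methoxymethoxy)phenyl]lithium | [Li]c1c(OC)cc(OC)cc1OCOC
F8 | step 1 | 2-iodo-1,5-dimethoxy-3-(methoxymethoxy)benzene | COCOc1cc(OC)cc(OC)c1I
F9 | step 3 | [2-(benzyloxy)-4,6-dimethoxyphenyl]lithium | [Li]c1c(OC)cc(OC)cc1OCc1ccccc1
F10 | step 3 | 1-[2-(benzyloxy)-4,6-dimethoxyphenyl]-2-ethoxyethan-1-one | CCOCC(=O)c1c(OC)cc(OC)cc1OCc1ccccc1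
F11 | step 3 | 1-[2-(benzyloxy)-4,6-dimethoxyphenyl]-2-ethoxyethenyl trifluoromethanesulfonate (alkene geometry not defined) | CCOC=C(OS(=O)(=O)C(F)(F)F)c1c(OC)cc(OC)cc1OCc1ccccc1
F12 | step 8 | diethyl 3,3'-[(4,6-diethoxy-4',6'-dimethoxybiphenyl-2,2'-diyl)bis(oxy)]bis[3-(4-methoxyphenyl)prop-2-enoate] (alkene geometry not defined) | CCOC(=O)C=C(Oc1cc(OCC)cc(OCC)c1-c1c(OC)cc(OC)cc1OC(=CC(=O)OCC)c1ccc(OC)cc1)c1ccc(OC)cc1
F13 | step 8 | 3,3'-[(4,6-diethoxy-4',6'-dimethoxybiphenyl-2,2'-diyl)bis(oxy)]bis[3-(4-methoxyphenyl)prop-2-enoic acid] (alkene geometry not defined) | OC(=O)C=C(Oc1cc(OCC)cc(OCC)c1-c1c(OC)cc(OC)cc1OC(=CC(O)=O)c1ccc(OC)cc1)c1ccc(OC)cc1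
F14 | step 9 | (2E,2'E)-1,1'-(4,6-diethoxy-2,2'-dihydroxy-4',6'-dimethoxybiphenyl-3,3'-diyl)bis[3-(4-methoxyphenyl)prop-2-en-1-one] | CCOc1c(C(=O)/C=C/c2ccc(OC)cc2)c(O)c(-c2c(OC)cc(OC)c(C(=O)/C=C/c3ccc(OC)cc3)c2O)c(OCC)c1
A1 | alternative 1 | 6,6'-(ethane-1,2-diyl)bis[2-(4-methoxyphenyl)-4H-pyran-4-one] | O=c1cc(-c2ccc(OC)cc2)oc(CCc2cc(=O)cc(-c3ccc(OC)cc3)o2)c1
A2 | alternative 1 | cupressuflavone 4',4'''-dimethyl ether | COc1ccc(cc1)-c1cc(=O)c2c(O)cc(O)c(c2o1)-c1c(O)cc(O)c2c(=O)cc(oc12)-c1ccc(OC)cc1
A3 | alternative 2 | di-tert-butylbis(3,5-dimethoxyphenoxy)silane | COc1cc(OC)cc(O[Si](Oc2cc(OC)cc(OC)c2)(C(C)(C)C)C(C)(C)C)c1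
A4 | alternative 2 | 6,6-di-tert-butyl-1,3,9,11-tetramethoxydibenzo[d,f][1,3,2]dioxasilepine | COc1cc(OC)c2c(c1)O[Si](C(C)(C)C)(C(C)(C)C)Oc1cc(OC)cc(OC)c1-2
A5 | alternative 3 | 6,6'-(ethane-1,2-diyl)bis(4-methoxy-2H-pyran-2-one) | COc1cc(=O)oc(CCc2cc(OC)cc(=O)o2)c1
A6 | alternative 3 | 4,4'-dimethoxybiphenyl-2,2',6,6'-tetraol | COc1cc(O)c(-c2c(O)cc(OC)cc2O)c(O)c1
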